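Ring A of the target hides a para-cresol: the oxygen on C3 is para to the methyl-bearing quaternary carbon C10 and ortho to C4. Ring A is therefore brought in as a flat methyl 5-methylsalicylate and ring B is closed onto it by a dearomatising allylic alkylation. In one operation an iridium phosphoramidite catalyst turns the phenol, which carries a dienyl carbonate chain on C5, into the bicyclic cross-conjugated dienone: the C9–C10 bond, the quaternary centre C10, the vinyl-bearing stereocentre C9 and the C8 methylidene group all arise together. The precursor is an achiral tetrasubstituted benzene made by lateral alkylation and Stille coupling.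

Key step: step 6

Remark on numbering: locants C1–C20 in the text are those of the labdane skeleton of the target (ring A: C1–C5 and C10; ring B: C5–C10; C17 is the methylidene carbon on C8; C18 the methyl and C19 the acetoxymethyl carbon on C4; C20 the methyl on C10; C11=C12 the side-chain alkene).

Assumption: with the (Ra,R,R) ligand the iridium catalyst is taken to open the face of C9 that leads to the (5R) configuration of 10; if the sense of induction is the opposite one, the (Sa,S,S) ligand is used instead.

Step 1
Reactants: 1 methyl 2-hydroxy-6-methylbenzoate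
Product: 2 methyl 3-bromo-6-hydroxy-2-methylbenzoate
Conditions: NBS (1.0 equiv), MeCN, 0 °C to rt, dark
Reagents that add atoms: N-bromosuccinimide, O=C1CCC(=O)N1Br
Why: Electrophilic aromatic bromination should go para to the free hydroxyl group, a position that the neighbouring methyl group also activates, in preference to the position ortho to the hydroxyl group.

Step 2
Reactants: 2 methyl 3-bromo-6-hydroxy-2-methylbenzoate
Product: 3 methyl 6-hydroxy-2,3-dimethylbenzoate
Conditions: MeB(OH)2, Pd(OAc)2 (3 mol %), SPhos (6 mol %), K3PO4, toluene/H2O, 90 °C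
Reagents that add atoms: methylboronic acid, CB(O)O
Why: Suzuki–Miyaura methylation of the aryl bromide should install the future C20 methyl group, the bulky electron-rich biarylphosphine tolerating the ortho substituent and the free phenol.

Step 3
Reactants: 3 methyl 6-hydroxy-2,3-dimethylbenzoate; 4 2,3-dibromoprop-1-ene
Product: 6 methyl 2-(3-bromobut-3-en-1-yl)-6-hydroxy-3-methylbenzoate, via benzylic dilithio species 5 (not isolated)
Conditions: LiN(i-Pr)2 (2.2 equiv), THF, −78 °C; then 4, −78 to −20 °C; 1 M HCl
Reagents that add atoms: none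
Why: Lateral lithiation should occur, after deprotonation of the phenol, only at the methyl group ortho to the ester (benzylic anion conjugated with the ester), and this carbanion should displace the allylic bromide of 4 by SN2 while the vinylic bromide stays.

Step 4
Reactants: 6 methyl 2-(3-bromobut-3-en-1-yl)-6-hydroxy-3-methylbenzoate; 7 (2E)-3-(tributylstannyl)prop-2-en-1-ol
Product: 8 methyl 6-hydroxy-2-[(4E)-6-hydroxy-3-methylidenehex-4-en-1-yl]-3-methylbenzoate
Conditions: Pd(PPh3)4 (5 mol %), CuI (10 mol %), DMF, 50 °C
Reagents that add atoms: none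
Why: Stille coupling of the 2-bromoalkene with the (E)-alkenylstannane should give the 2-substituted diene with retention of alkene geometry and needs no protection of the phenol, the ester or the alcohol.

Step 5
Reactants: 8 methyl 6-hydroxy-2-[(4E)-6-hydroxy-3-methylidenehex-4-en-1-yl]-3-methylbenzoate
Product: 9 methyl 6-hydroxy-2-[(4E)-6-[(methoxycarbonyl)oxy]-3-methylidenehex-4-en-1-yl]-3-methylbenzoate
Conditions: ClCO2Me (1.1 equiv), pyridine, CH2Cl2, −20 °C
Reagents that add atoms: methyl chloroformate, COC(=O)Cl
Why: O-Acylation of the primary allylic alcohol should be much faster at low temperature than that of the phenol, which is hydrogen-bonded to the ester, and it gives the allylic carbonate needed as leaving group.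

Step 6
Reactants: 9 methyl 6-hydroxy-2-[(4E)-6-[(methoxycarbonyl)oxy]-3-methylidenehex-4-en-1-yl]-3-methylbenzoate
Product: 10 methyl (4aS,5R)-5-ethenyl-4a-methyl-6-methylidene-2-oxo-2,4a,5,6,7,8-hexahydronaphthalene-1-carboxylate
Conditions: [Ir(cod)Cl]2 (2.5 mol %), (Ra)-BINOL N,N-bis[(R)-1-phenylethyl]phosphoramidite (5 mol %), n-PrNH2 (catalyst activation, then removed), Cs2CO3, THF, 0.02 M, 50 °C
Reagents that add atoms: none
Why: Proposed new method: the cyclometalated iridium phosphoramidite catalyst should ionise the dienyl carbonate with loss of CO2 and methoxide to a π-allyl complex of trivalent iridium spanning C9–C11–C12, and the phenolate should attack its substituted terminus C9 through the para carbon (C10) anti to iridium; the closest known reactions are the iridium-catalysed intramolecular asymmetric allylic dearomatisation of para-tethered phenols to spirocyclohexadienones and the palladium-catalysed enantioselective dearomative cyclisation of 3-tethered 4-methylphenols at the methyl-bearing para carbon. Ring B closes in a 6-exo mode on the allyl terminus, so that the vinyl group (C11=C12) and the C8 methylidene group stay exocyclic. C9 is set by the ligand, which fixes the face of the allyl terminus that is open to outer-sphere attack. C10 follows from C9 through a chair-like transition state in which the iridium-bound allyl unit points away from the arene, which places H9 anti to the C10 methyl group. The step needs para C-alkylation over ortho C-alkylation, O-alkylation and attack at C12 or C17: the ortho carbon C4 is blocked by the ester and flanked on both sides, O-alkylation within the molecule would need a meta-bridged eight-membered ring and is suppressed between molecules by dilution, and attack at C12 or C17 would give eight- or seven-membered rings against the preference of iridium for the substituted terminus. Because C10 carries a methyl group, the cross-conjugated dienone cannot rearomatise.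

Step 7
Reactants: 10 methyl (4aS,5R)-5-ethenyl-4a-methyl-6-methylidene-2-oxo-2,4a,5,6,7,8-hexahydronaphthalene-1-carboxylate
Product: 12 methyl (4aS,5R)-5-ethenyl-4a-methyl-6-methylidene-2-oxo-2,3,4,4a,5,6,7,8-octahydronaphthalene-1-carboxylate, via silyl enol ether 11 (not isolated)
Conditions: [(Ph3P)CuH]6 (5 mol %), PhMe2SiH (1.2 equiv), toluene, 0 °C to rt; then 1 M HCl, THF
Reagents that add atoms: none
Why: Copper hydride conjugate reduction (1,4-hydrosilylation) should deliver hydride to the unhindered β-CH (C1) of the disubstituted enone arm and not to the fully substituted C5 of the other arm, and it leaves the isolated alkenes and the ester untouched; hydrolysis of the silyl enol ether gives the ketone.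

Step 8
Reactants: 12 methyl (4aS,5R)-5-ethenyl-4a-methyl-6-methylidene-2-oxo-2,3,4,4a,5,6,7,8-octahydronaphthalene-1-carboxylate
Product: 14 methyl (1S,4aR,5R,8aS)-5-ethenyl-1,4a-dimethyl-6-methylidene-2-oxodecahydronaphthalene-1-carboxylate, via lithium enolate 13 (not isolated)
Conditions: Li (2.2 equiv), NH3(l)/THF, t-BuOH (1.0 equiv), −78 °C; then MeI (excess), −78 to −33 °C
Reagents that add atoms: iodomethane, CI
Why: In this dissolving-metal reductive alkylation, protonation of the β-carbanion at C5 should give the trans ring fusion (H5 anti to the C10 methyl group), and the regiospecifically formed lithium β-keto ester enolate should be methylated at C4 on the face anti to the axial C10 methyl group, which leaves the ester axial and the new methyl group equatorial.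

Step 9
Reactants: 14 methyl (1S,4aR,5R,8aS)-5-ethenyl-1,4a-dimethyl-6-methylidene-2-oxodecahydronaphthalene-1-carboxylate
Product: 15 (1R,2R,4aR,5R,8aS)-5-ethenyl-1-(hydroxymethyl)-1,4a-dimethyl-6-methylidenedecahydronaphthalen-2-ol
Conditions: LiAlH4 (2 equiv), THF, 0 °C to rt; aqueous NaOH work-up
Reagents that add atoms: none
Why: Hydride reduction with LiAlH4 takes the ketone and the ester in one operation, and hydride should add to the C3 carbonyl axially, on the face away from the axial C4 substituent, which gives the equatorial 3-hydroxyl group cis to the hydroxymethyl group.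

Step 10
Reactants: 15 (1R,2R,4aR,5R,8aS)-5-ethenyl-1-(hydroxymethyl)-1,4a-dimethyl-6-methylidenedecahydronaphthalen-2-ol
Product: 16 [(1R,2R,4aR,5R,8aS)-5-ethenyl-2-hydroxy-1,4a-dimethyl-6-methylidenedecahydronaphthalen-1-yl]methyl acetate
Conditions: AcCl (1.05 equiv), 2,4,6-collidine, CH2Cl2, −78 °C
Reagents that add atoms: acetyl chloride, CC(=O)Cl
Why: In this chemoselective O-acylation with a hindered pyridine base at low temperature, acetyl chloride should acylate the primary hydroxyl group much faster than the secondary one next to the quaternary carbon.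

Step 11
Reactants: 16 [(1R,2R,4aR,5R,8aS)-5-ethenyl-2-hydroxy-1,4a-dimethyl-6-methylidenedecahydronaphthalen-1-yl]methyl acetate; 17 3-bromofuran-2(5H)-one
Product: 18 [(1R,2R,4aR,5R,8aS)-2-hydroxy-1,4a-dimethyl-6-methylidene-5-[(E)-2-(2-oxo-2,5-dihydrofuran-3-yl)ethenyl]decahydronaphthalen-1-yl]methyl acetate
Conditions: Pd(OAc)2 (10 mol %), P(o-tol)3 (20 mol %), NaHCO3, n-Bu4NCl, DMF, 70 °C
Reagents that add atoms: none
Why: In this Mizoroki–Heck reaction the alkenylpalladium species from the α-bromobutenolide should add to the terminal carbon C12 of the monosubstituted alkene, and syn β-hydride elimination should then give the conjugated (E)-diene, while the 1,1-disubstituted methylidene group reacts much more slowly.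

Compound list
1 | methyl 2-hydroxy-6-methylbenzoate | COC(=O)c1c(C)cccc1O | starting material
2 | methyl 3-bromo-6-hydroxy-2-methylbenzoate | COC(=O)c1c(C)c(Br)ccc1O | intermediate
3 | methyl 6-hydroxy-2,3-dimethylbenzoate | COC(=O)c1c(C)c(C)ccc1O | intermediate
4 | 2,3-dibromoprop-1-ene | C=C(Br)CBr | starting material
5 | benzylic dilithio species of 3 (lithium phenoxide, lithiated 2-methyl group; not isolated) | COC(=O)c1c(C[Li])c(C)ccc1O[Li] | intermediate
6 | methyl 2-(3-bromobut-3-en-1-yl)-6-hydroxy-3-methylbenzoate | COC(=O)c1c(CCC(Br)=C)c(C)ccc1O | intermediate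
7 | (2E)-3-(tributylstannyl)prop-2-en-1-ol | CCCC[Sn](CCCC)(CCCC)/C=C/CO | starting material
8 | methyl 6-hydroxy-2-[(4E)-6-hydroxy-3-methylidenehex-4-en-1-yl]-3-methylbenzoate | COC(=O)c1c(CCC(=C)/C=C/CO)c(C)ccc1O | intermediate
9 | methyl 6-hydroxy-2-[(4E)-6-[(methoxycarbonyl)oxy]-3-methylidenehex-4-en-1-yl]-3-methylbenzoate | COC(=O)OC/C=C/C(=C)CCc1c(C)ccc(O)c1C(=O)OC | intermediate
10 | methyl (4aS,5R)-5-ethenyl-4a-methyl-6-methylidene-2-oxo-2,4a,5,6,7,8-hexahydronaphthalene-1-carboxylate | C=C1CCC2=C(C(=O)OC)C(=O)C=C[C@@]2(C)[C@@H]1C=C | intermediate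
11 | methyl (4aS,5R)-2-{[dimethyl(phenyl)silyl]oxy}-5-ethenyl-4a-methyl-6-methylidene-4,4a,5,6,7,8-hexahydronaphthalene-1-carboxylate (silyl enol ether, not isolated) | C=C1CCC2=C(C(=O)OC)C(O[Si](C)(C)c3ccccc3)=CC[C@@]2(C)[C@@H]1C=C | intermediate
12 | methyl (4aS,5R)-5-ethenyl-4a-methyl-6-methylidene-2-oxo-2,3,4,4a,5,6,7,8-octahydronaphthalene-1-carboxylate | C=C1CCC2=C(C(=O)OC)C(=O)CC[C@@]2(C)[C@@H]1C=C | intermediate
13 | lithium enolate of methyl (4aR,5R,8aS)-5-ethenyl-4a-methyl-6-methylidene-2-oxodecahydronaphthalene-1-carboxylate (not isolated) | C=C1CC[C@@H]2C(C(=O)OC)=C(O[Li])CC[C@@]2(C)[C@@H]1C=C | intermediate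
14 | methyl (1S,4aR,5R,8aS)-5-ethenyl-1,4a-dimethyl-6-methylidene-2-oxodecahydronaphthalene-1-carboxylate | C=C1CC[C@@H]2[C@](C)(C(=O)OC)C(=O)CC[C@@]2(C)[C@@H]1C=C | intermediate
15 | (1R,2R,4aR,5R,8aS)-5-ethenyl-1-(hydroxymethyl)-1,4a-dimethyl-6-methylidenedecahydronaphthalen-2-ol | C=C1CC[C@@H]2[C@](C)(CO)[C@H](O)CC[C@@]2(C)[C@@H]1C=C | intermediate
16 | [(1R,2R,4aR,5R,8aS)-5-ethenyl-2-hydroxy-1,4a-dimethyl-6-methylidenedecahydronaphthalen-1-yl]methyl acetate | C=C1CC[C@@H]2[C@](C)(COC(C)=O)[C@H](O)CC[C@@]2(C)[C@@H]1C=C | intermediate
17 | 3-bromofuran-2(5H)-one | O=C1OCC=C1Br | starting material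
18 | [(1R,2R,4aR,5R,8aS)-2-hydroxy-1,4a-dimethyl-6-methylidene-5-[(E)-2-(2-oxo-2,5-dihydrofuran-3-yl)ethenyl]decahydronaphthalen-1-yl]methyl acetate | C=C1CC[C@@H]2[C@](C)(COC(C)=O)[C@H](O)CC[C@@]2(C)[C@@H]1/C=C/C1=CCOC1=O | target

Total step count: 11
Longest linear sequence: 11 steps (1 to 18)

Steps most likely to fail

Step 6 (Proposed new method). What may go wrong: the electron-poor phenolate may react too slowly, may attack through the ester-bearing ortho carbon, or may be allylated on oxygen between two molecules, and the two faces of the arene may be poorly distinguished. The fallback uses known chemistry, sets out from 4 and 7 and comes back to the route at 12. The iridium-catalysed allylic ring closure is kept, but it is run with a β-keto ester, the standard carbon nucleophile of this reaction, and ring A is then built by Robinson annulation. Methyl 2-methyl-3-oxobutanoate is converted (NaH, then n-BuLi, THF, 0 °C) into its sodium lithium dianion F1, which is alkylated at the terminal carbon by 4 to give methyl 6-bromo-2-methyl-3-oxohept-6-enoate F2. Stille coupling with 7 (Pd(PPh3)4, CuI, DMF) should give methyl (7E)-9-hydroxy-2-methyl-6-methylidene-3-oxonon-7-enoate F3, and methyl chloroformate with pyridine its carbonate, methyl (7E)-9-[(methoxycarbonyl)oxy]-2-methyl-6-methylidene-3-oxonon-7-enoate F4. With the catalyst of step 6 the stabilised enolate should close the six-membered ring at the substituted allyl terminus to give methyl (2R)-2-ethenyl-1-methyl-3-methylidene-6-oxocyclohexane-1-carboxylate F5 (either C1 epimer serves). Krapcho dealkoxycarbonylation (LiCl, wet DMSO, 140 °C) should give (3S)-3-ethenyl-2-methyl-4-methylidenecyclohexan-1-one F6. Robinson annulation with methyl 3-oxopent-4-enoate, released in the flask from commercial methyl 5-methoxy-3-oxopentanoate (NaOMe, MeOH, 0 °C to rt), should pass through the Michael adduct methyl 5-[(1S,2R)-2-ethenyl-1-methyl-3-methylidene-6-oxocyclohexyl]-3-oxopentanoate F7, the acceptor entering at the more substituted α-carbon anti to the neighbouring vinyl group, and aldol condensation with loss of water closes ring A to 12.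

Step 7. What may go wrong: loss of chemoselectivity between the two enone arms of 10, or reduction of both. The fallback sets out from 10 and comes back at 14, and it differentiates the arms electronically instead of sterically by reversing the order of the two reductions. Dissolving-metal reduction of 10 (Li, NH3/THF, t-BuOH, −78 °C) should place the electrons in the doubly activated C4=C5 bond and give, after protonation at C5, the lithium enolate of methyl (4aR,5R,8aS)-5-ethenyl-4a-methyl-6-methylidene-2-oxo-2,4a,5,6,7,8,8a-heptahydronaphthalene-1-carboxylate F8. Trapping with MeI should give methyl (1S,4aR,5R,8aS)-5-ethenyl-1,4a-dimethyl-6-methylidene-2-oxo-1,2,4a,5,6,7,8,8a-octahydronaphthalene-1-carboxylate F9. The single enone that remains is then reduced with [(Ph3P)CuH]6 and PhMe2SiH through methyl (1S,4aR,5R,8aS)-2-{[dimethyl(phenyl)silyl]oxy}-5-ethenyl-1,4a-dimethyl-6-methylidene-1,4,4a,5,6,7,8,8a-octahydronaphthalene-1-carboxylate F10, which is hydrolysed to 14.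

Step 11. What may go wrong: decomposition of the base-sensitive bromobutenolide, or migration of the double bonds by palladium hydride before the coupling is complete. The fallback sets out from 16 and comes back at 18, and it replaces the Heck reaction by metathesis followed by cross-coupling. Cross-metathesis of 16 with 4,4,5,5-tetramethyl-2-vinyl-1,3,2-dioxaborolane (second-generation Grubbs catalyst, CH2Cl2, 40 °C) should give [(1R,2R,4aR,5R,8aS)-2-hydroxy-1,4a-dimethyl-6-methylidene-5-[(E)-2-(4,4,5,5-tetramethyl-1,3,2-dioxaborolan-2-yl)ethenyl]decahydronaphthalen-1-yl]methyl acetate F11, and Suzuki–Miyaura coupling with 17 (Pd(dppf)Cl2, K3PO4, THF/H2O, rt) should give 18.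

Further compounds
F1 | step 6 | sodium lithium dianion of methyl 2-methyl-3-oxobutanoate | [Li]CC(O[Na])=C(C)C(=O)OC
F2 | step 6 | methyl 6-bromo-2-methyl-3-oxohept-6-enoate | COC(=O)C(C)C(=O)CCC(Br)=C
F3 | step 6 | methyl (7E)-9-hydroxy-2-methyl-6-methylidene-3-oxonon-7-enoate | COC(=O)C(C)C(=O)CCC(=C)/C=C/CO
F4 | step 6 | methyl (7E)-9-[(methoxycarbonyl)oxy]-2-methyl-6-methylidene-3-oxonon-7-enoate | COC(=O)OC/C=C/C(=C)CCC(=O)C(C)C(=O)OC
F5 | step 6 | methyl (2R)-2-ethenyl-1-methyl-3-methylidene-6-oxocyclohexane-1-carboxylate | C=C1CCC(=O)C(C)(C(=O)OC)[C@@H]1C=C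
F6 | step 6 | (3S)-3-ethenyl-2-methyl-4-methylidenecyclohexan-1-one | C=C1CCC(=O)C(C)[C@@H]1C=C
F7 | step 6 | methyl 5-[(1S,2R)-2-ethenyl-1-methyl-3-methylidene-6-oxocyclohexyl]-3-oxopentanoate | C=C1CCC(=O)[C@@](C)(CCC(=O)CC(=O)OC)[C@@H]1C=C
F8 | step 7 | lithium enolate of methyl (4aR,5R,8aS)-5-ethenyl-4a-methyl-6-methylidene-2-oxo-2,4a,5,6,7,8,8a-heptahydronaphthalene-1-carboxylate | C=C1CC[C@@H]2C(C(=O)OC)=C(O[Li])C=C[C@@]2(C)[C@@H]1C=C
F9 | step 7 | methyl (1S,4aR,5R,8aS)-5-ethenyl-1,4a-dimethyl-6-methylidene-2-oxo-1,2,4a,5,6,7,8,8a-octahydronaphthalene-1-carboxylate | C=C1CC[C@@H]2[C@](C)(C(=O)OC)C(=O)C=C[C@@]2(C)[C@@H]1C=C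
F10 | step 7 | methyl (1S,4aR,5R,8aS)-2-{[dimethyl(phenyl)silyl]oxy}-5-ethenyl-1,4a-dimethyl-6-methylidene-1,4,4a,5,6,7,8,8a-octahydronaphthalene-1-carboxylate | C=C1CC[C@@H]2[C@](C)(C(=O)OC)C(O[Si](C)(C)c3ccccc3)=CC[C@@]2(C)[C@@H]1C=C
F11 | step 11 | [(1R,2R,4aR,5R,8aS)-2-hydroxy-1,4a-dimethyl-6-methylidene-5-[(E)-2-(4,4,5,5-tetramethyl-1,3,2-dioxaborolan-2-yl)ethenyl]decahydronaphthalen-1-yl]methyl acetate | C=C1CC[C@@H]2[C@](C)(COC(C)=O)[C@H](O)CC[C@@]2(C)[C@@H]1/C=C/B1OC(C)(C)C(C)(C)O1
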